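The flavanone ring C is disconnected across O1–C8a and C2–C3, a formal [4+2] union of an aldehyde C=O with the C3–C4–C4a–C8a unit of a ring-A fluoro ketone. The key step exploits C8a, which lies ortho to the C4 carbonyl and meta to both ring-A oxygens and is therefore open to SNAr, and the doubly activated C3–H. In one flask a catalytic asymmetric Mukaiyama aldol joins C2 to C3 and sets C2; fluoride then frees the alkoxide O1, which displaces fluoride at C8a, and C3 settles trans. The precursor is the silyl enol ether of a pentabenzylated 2-fluoro deoxybenzoin that already carries the flavone.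

Key step: step 6

Remark: the target is read as the 2,3-trans flavanone with 2R,3S configuration.
Remark: compound 5 is taken as a catalogue compound.
Remark: the (acyloxy)borane from natural (2R,3R)-tartaric acid is taken to direct the enol silane to the Re face of the aryl aldehyde; if this substrate shows the opposite sense, the catalyst from (2S,3S)-tartaric acid is used.

Step 1
Reactants: 1 1-(2,4,6-trifluorophenyl)ethan-1-one; 2 benzyl alcohol
Product: 4 1-[2,4-bis(benzyloxy)-6-fluorophenyl]ethan-1-one, via difluoro monoether 3 (not isolated)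
Conditions: 2 (2.1 equiv), NaH (2.1 equiv), THF, 0 °C; then added to 1, DMF, −20 °C → rt
Reagents that add atoms: none
Why: Twofold nucleophilic aromatic substitution (SNAr): the acetyl group activates the para and then one ortho fluorine toward benzyloxide, and the last fluorine should survive two equivalents of alkoxide because two alkoxy donors have by then weakened the carbonyl as an activating group.

Step 2
Reactants: 5 1-[2,4-bis(benzyloxy)-6-hydroxyphenyl]ethan-1-one; 6 4-(benzyloxy)-3-bromobenzaldehyde
Product: 7 (E)-1-[2,4-bis(benzyloxy)-6-hydroxyphenyl]-3-[4-(benzyloxy)-3-bromophenyl]prop-2-en-1-one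
Conditions: KOH (50% aq.), EtOH, rt
Reagents that add atoms: none
Why: Claisen–Schmidt aldol condensation of a methyl ketone with a non-enolisable aryl aldehyde should give the (E)-2'-hydroxychalcone, the benzyl ethers and the aryl bromide being inert to hydroxide.

Step 3
Reactants: 7 (E)-1-[2,4-bis(benzyloxy)-6-hydroxyphenyl]-3-[4-(benzyloxy)-3-bromophenyl]prop-2-en-1-one
Product: 9 5,7-bis(benzyloxy)-2-[4-(benzyloxy)-3-bromophenyl]-4H-chromen-4-one, via racemic flavanone 8 (not isolated)
Conditions: I2 (10 mol%), DMSO, 130 °C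
Reagents that add atoms: none
Why: Iodine-catalysed oxidative cyclisation of a 2'-hydroxychalcone: oxa-Michael closure to the flavanone, α-iodination and loss of HI should give the flavone while DMSO returns HI to I2.

Step 4
Reactants: 4 1-[2,4-bis(benzyloxy)-6-fluorophenyl]ethan-1-one; 9 5,7-bis(benzyloxy)-2-[4-(benzyloxy)-3-bromophenyl]-4H-chromen-4-one
Product: 10 5,7-bis(benzyloxy)-2-[4-(benzyloxy)-3-{2-[2,4-bis(benzyloxy)-6-fluorophenyl]-2-oxoethyl}phenyl]-4H-chromen-4-one
Conditions: 4 (1.3 equiv), Pd2(dba)3 (2.5 mol%), Xantphos (6 mol%), K3PO4, toluene, 80 °C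
Reagents that add atoms: none
Why: Palladium-catalysed α-arylation of an aryl methyl ketone (Buchwald–Hartwig type) should couple the enolate of 4 once with the aryl bromide, because the more acidic product rests as its hindered enolate, and the mild base K3PO4 should spare the aryl fluoride and the flavone.

Step 5
Reactants: 10 5,7-bis(benzyloxy)-2-[4-(benzyloxy)-3-{2-[2,4-bis(benzyloxy)-6-fluorophenyl]-2-oxoethyl}phenyl]-4H-chromen-4-one
Product: 11 5,7-bis(benzyloxy)-2-[4-(benzyloxy)-3-{(Z)-2-[2,4-bis(benzyloxy)-6-fluorophenyl]-2-[(trimethylsilyl)oxy]ethenyl}phenyl]-4H-chromen-4-one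
Conditions: TMSOTf, Et3N, CH2Cl2, 0 °C; NaHCO3 work-up, used crude
Reagents that add atoms: trimethylsilyl trifluoromethanesulfonate, C[Si](C)(C)OS(=O)(=O)C(F)(F)F
Why: Soft enolisation (silyl triflate and amine) of the CH2 group, which is both α to the ketone and benzylic, should give the thermodynamically preferred (Z)-silyl enol ether with the two aryl groups trans.

Step 6
Reactants: 11 5,7-bis(benzyloxy)-2-[4-(benzyloxy)-3-{(Z)-2-[2,4-bis(benzyloxy)-6-fluorophenyl]-2-[(trimethylsilyl)oxy]ethenyl}phenyl]-4H-chromen-4-one; 12 4-(benzyloxy)benzaldehyde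
Product: 15 (2R,3S)-5,7-bis(benzyloxy)-2-[4-(benzyloxy)phenyl]-3-[2-(benzyloxy)-5-(5,7-bis(benzyloxy)-4-oxo-4H-chromen-2-yl)phenyl]chroman-4-one, via syn-aldol silyl ether 13 (not isolated), via cis-flavanone 14 (not isolated)
Conditions: 12 (1.5 equiv), (acyloxy)borane from (2R,3R)-2-O-(2,6-diisopropoxybenzoyl)tartaric acid and BH3·THF (30 mol%), EtCN, −78 °C; then Bu4N[Ph3SiF2] (1.0 equiv), THF, −40 → 0 °C; AcOH quench
Reagents that add atoms: none
Why: The chiral boron Lewis acid binds the aldehyde and the enol silane attacks its Re face through an open transition state with silyl transfer to the aldolate oxygen (Mukaiyama aldol), forming C2–C3; fluoride then removes the silyl group and the alkoxide O1 adds to C8a and expels fluoride (intramolecular SNAr through a Meisenheimer intermediate), the released fluoride carrying the chain and fluorotrimethylsilane acting as the sink. The closest known reaction types are the (acyloxy)borane-catalysed aldol addition of ketone silyl enol ethers to aryl aldehydes and the alkoxide SNAr closure of ortho-fluoroaryl β-hydroxy ketones to chroman-4-ones, which together are the arene counterpart of a Danishefsky-diene hetero-Diels–Alder annulation. Ring C closes by an addition–elimination that is formally 6-endo-trig, because the C4a=C8a bond of the aryl ketone (a vinylogous acyl fluoride) lies inside the new ring, followed by loss of fluoride. C2 is set by the catalyst (Re-face attack gives 2R) and is not touched afterwards, whereas C3 is first set syn by the aldol (cis-flavanone 14) and should then equilibrate through the enolate under the fluoride to the trans-diequatorial 3S isomer, so the simple diastereoselectivity of the aldol does not matter. The step needs facial selectivity at the aldehyde, which the catalyst supplies, and ring closure faster than retro-aldol cleavage or dehydration, which the substrate secures by placing C8a ortho to the carbonyl and meta to both benzyloxy groups (no resonance deactivation at the carbon attacked) and by the six-membered geometry, while the weakly basic silicate fluoride source keeps the concentration of free alkoxide low.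

Step 7
Reactants: 15 (2R,3S)-5,7-bis(benzyloxy)-2-[4-(benzyloxy)phenyl]-3-[2-(benzyloxy)-5-(5,7-bis(benzyloxy)-4-oxo-4H-chromen-2-yl)phenyl]chroman-4-one
Product: 16 (2R,3S)-5,7-dihydroxy-2-(4-hydroxyphenyl)-3-[2-hydroxy-5-(5,7-dihydroxy-4-oxo-4H-chromen-2-yl)phenyl]chroman-4-one
Conditions: H2 (1 atm), Pd/C (10 wt%), THF–MeOH, rt; neutral work-up
Reagents that add atoms: none
Why: Palladium-catalysed hydrogenolysis of the six benzyl aryl ethers is neutral, so C3 is not enolised and ring C is not opened, and the flavone C2=C3 bond and the ketones should be reduced far more slowly than the O-benzyl groups are cleaved.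

Compound list
1 | 1-(2,4,6-trifluorophenyl)ethan-1-one | CC(=O)c1c(F)cc(F)cc1F | starting material
2 | benzyl alcohol | OCc1ccccc1 | starting material
3 | 1-[4-(benzyloxy)-2,6-difluorophenyl]ethan-1-one | CC(=O)c1c(F)cc(OCc2ccccc2)cc1F | intermediate
4 | 1-[2,4-bis(benzyloxy)-6-fluorophenyl]ethan-1-one | CC(=O)c1c(F)cc(OCc2ccccc2)cc1OCc1ccccc1 | intermediate
5 | 1-[2,4-bis(benzyloxy)-6-hydroxyphenyl]ethan-1-one | CC(=O)c1c(O)cc(OCc2ccccc2)cc1OCc1ccccc1 | starting material
6 | 4-(benzyloxy)-3-bromobenzaldehyde | O=Cc1ccc(OCc2ccccc2)c(Br)c1 | starting material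
7 | (E)-1-[2,4-bis(benzyloxy)-6-hydroxyphenyl]-3-[4-(benzyloxy)-3-bromophenyl]prop-2-en-1-one | O=C(/C=C/c1ccc(OCc2ccccc2)c(Br)c1)c1c(O)cc(OCc2ccccc2)cc1OCc1ccccc1 | intermediate
8 | racemic 5,7-bis(benzyloxy)-2-[4-(benzyloxy)-3-bromophenyl]chroman-4-one | O=C1CC(c2ccc(OCc3ccccc3)c(Br)c2)Oc2cc(OCc3ccccc3)cc(OCc3ccccc3)c12 | intermediate
9 | 5,7-bis(benzyloxy)-2-[4-(benzyloxy)-3-bromophenyl]-4H-chromen-4-one | O=c1cc(-c2ccc(OCc3ccccc3)c(Br)c2)oc2cc(OCc3ccccc3)cc(OCc3ccccc3)c12 | intermediate
10 | 5,7-bis(benzyloxy)-2-[4-(benzyloxy)-3-{2-[2,4-bis(benzyloxy)-6-fluorophenyl]-2-oxoethyl}phenyl]-4H-chromen-4-one | O=C(Cc1cc(-c2cc(=O)c3c(OCc4ccccc4)cc(OCc4ccccc4)cc3o2)ccc1OCc1ccccc1)c1c(F)cc(OCc2ccccc2)cc1OCc1ccccc1 | intermediate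
11 | 5,7-bis(benzyloxy)-2-[4-(benzyloxy)-3-{(Z)-2-[2,4-bis(benzyloxy)-6-fluorophenyl]-2-[(trimethylsilyl)oxy]ethenyl}phenyl]-4H-chromen-4-one | C[Si](C)(C)O/C(=C\c1cc(-c2cc(=O)c3c(OCc4ccccc4)cc(OCc4ccccc4)cc3o2)ccc1OCc1ccccc1)c1c(F)cc(OCc2ccccc2)cc1OCc1ccccc1 | intermediate
12 | 4-(benzyloxy)benzaldehyde | O=Cc1ccc(OCc2ccccc2)cc1 | starting material
13 | (2R,3R)-1-[2,4-bis(benzyloxy)-6-fluorophenyl]-2-[2-(benzyloxy)-5-(5,7-bis(benzyloxy)-4-oxo-4H-chromen-2-yl)phenyl]-3-[4-(benzyloxy)phenyl]-3-[(trimethylsilyl)oxy]propan-1-one (syn aldol) | C[Si](C)(C)O[C@@H](c1ccc(OCc2ccccc2)cc1)[C@H](C(=O)c1c(F)cc(OCc2ccccc2)cc1OCc1ccccc1)c1cc(-c2cc(=O)c3c(OCc4ccccc4)cc(OCc4ccccc4)cc3o2)ccc1OCc1ccccc1 | intermediate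
14 | (2R,3R)-5,7-bis(benzyloxy)-2-[4-(benzyloxy)phenyl]-3-[2-(benzyloxy)-5-(5,7-bis(benzyloxy)-4-oxo-4H-chromen-2-yl)phenyl]chroman-4-one (2,3-cis) | O=C1c2c(OCc3ccccc3)cc(OCc3ccccc3)cc2O[C@@H](c2ccc(OCc3ccccc3)cc2)[C@H]1c1cc(-c2cc(=O)c3c(OCc4ccccc4)cc(OCc4ccccc4)cc3o2)ccc1OCc1ccccc1 | intermediate
15 | (2R,3S)-5,7-bis(benzyloxy)-2-[4-(benzyloxy)phenyl]-3-[2-(benzyloxy)-5-(5,7-bis(benzyloxy)-4-oxo-4H-chromen-2-yl)phenyl]chroman-4-one (2,3-trans) | O=C1c2c(OCc3ccccc3)cc(OCc3ccccc3)cc2O[C@@H](c2ccc(OCc3ccccc3)cc2)[C@@H]1c1cc(-c2cc(=O)c3c(OCc4ccccc4)cc(OCc4ccccc4)cc3o2)ccc1OCc1ccccc1 | intermediate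
16 | (2R,3S)-5,7-dihydroxy-2-(4-hydroxyphenyl)-3-[2-hydroxy-5-(5,7-dihydroxy-4-oxo-4H-chromen-2-yl)phenyl]chroman-4-one (2,3-trans) | O=C1c2c(O)cc(O)cc2O[C@@H](c2ccc(O)cc2)[C@@H]1c1cc(-c2cc(=O)c3c(O)cc(O)cc3o2)ccc1O | target

Total step count: 7.
Longest linear sequence: 6 steps (steps 2, 3, 4, 5, 6 and 7, from 5 and 6).

The three steps most likely to fail, with one fallback each

The step most at risk is step 6. Enantiopurity may be lost if the freed alkoxide undergoes retro-aldol cleavage and re-addition, or dehydration, before it closes the ring. Turnover may be slow because the flavone carbonyl competes with the aldehyde for the boron Lewis acid. The cis-to-trans equilibration at C3 may stay incomplete, or be accompanied by base-induced opening of ring C, which would erode the configuration at C2. The fallback sets out from 10 (bypassing 11) and 12 and comes back at 15. Ketone 10 is deprotonated with KN(SiMe3)2 in THF at −78 °C, 12 is added and the mixture is warmed to 0 °C with 18-crown-6. The racemic potassium 1-[4-(benzyloxy)phenyl]-3-[2,4-bis(benzyloxy)-6-fluorophenyl]-2-[2-(benzyloxy)-5-(5,7-bis(benzyloxy)-4-oxo-4H-chromen-2-yl)phenyl]-3-oxopropan-1-olate F1, the aldolate of 10 and 12 as a mixture of diastereomers, should then close by the same intramolecular SNAr and equilibrate at C3 to the racemic trans-flavanone, that is 15 together with its enantiomer (2S,3R)-5,7-bis(benzyloxy)-2-[4-(benzyloxy)phenyl]-3-[2-(benzyloxy)-5-(5,7-bis(benzyloxy)-4-oxo-4H-chromen-2-yl)phenyl]chroman-4-one F2. Preparative chromatography on a chiral stationary phase (amylose tris(3,5-dimethylphenylcarbamate), supercritical CO2–MeOH) then delivers 15. The same two bonds are still made in one operation, and control by the catalyst is replaced by resolution.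

Second in risk is step 4. Oxidative addition and reductive elimination at the ortho-benzyloxy aryl bromide may be slow, a second arylation may occur, and the base may degrade the fluoro ketone on prolonged heating. The fallback reverses the polarity of the coupling; it sets out from 4 and 9 and comes back at 10. Ketone 4 is brominated with CuBr2 in EtOAc–CHCl3 at reflux to 2-bromo-1-[2,4-bis(benzyloxy)-6-fluorophenyl]ethan-1-one F3. Bromide 9 is converted by Miyaura borylation (B2pin2, Pd(dppf)Cl2, KOAc, dioxane, 90 °C) into 5,7-bis(benzyloxy)-2-[4-(benzyloxy)-3-(4,4,5,5-tetramethyl-1,3,2-dioxaborolan-2-yl)phenyl]-4H-chromen-4-one F4. Suzuki–Miyaura coupling of the α-bromo ketone with the aryl boronate (Pd(OAc)2, P(o-tolyl)3, K3PO4, THF with a little water, rt to 40 °C) should then give 10.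

Third in risk is step 1. The second substitution may go to the other ortho position after an ortho-first event, a third substitution may follow, and part of the ketone may be consumed through its enolate. The fallback makes the C–F bond instead of the two C–O bonds; it sets out from 5, which the route already uses, and comes back at 4. Deoxyfluorination of the phenol with 1,3-bis(2,6-diisopropylphenyl)-2,2-difluoro-2,3-dihydro-1H-imidazole and CsF in toluene at 110 °C should give 4 directly, the ortho acetyl group and the meta position of both benzyloxy groups favouring the concerted substitution. No new compound is made on the way, which the entry F0 records.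

Further compounds
F1 | step 6 | racemic potassium 1-[4-(benzyloxy)phenyl]-3-[2,4-bis(benzyloxy)-6-fluorophenyl]-2-[2-(benzyloxy)-5-(5,7-bis(benzyloxy)-4-oxo-4H-chromen-2-yl)phenyl]-3-oxopropan-1-olate | [K+].[O-]C(c1ccc(OCc2ccccc2)cc1)C(C(=O)c1c(F)cc(OCc2ccccc2)cc1OCc1ccccc1)c1cc(-c2cc(=O)c3c(OCc4ccccc4)cc(OCc4ccccc4)cc3o2)ccc1OCc1ccccc1
F2 | step 6 | (2S,3R)-5,7-bis(benzyloxy)-2-[4-(benzyloxy)phenyl]-3-[2-(benzyloxy)-5-(5,7-bis(benzyloxy)-4-oxo-4H-chromen-2-yl)phenyl]chroman-4-one | O=C1c2c(OCc3ccccc3)cc(OCc3ccccc3)cc2O[C@H](c2ccc(OCc3ccccc3)cc2)[C@H]1c1cc(-c2cc(=O)c3c(OCc4ccccc4)cc(OCc4ccccc4)cc3o2)ccc1OCc1ccccc1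
F3 | step 4 | 2-bromo-1-[2,4-bis(benzyloxy)-6-fluorophenyl]ethan-1-one | O=C(CBr)c1c(F)cc(OCc2ccccc2)cc1OCc1ccccc1
F4 | step 4 | 5,7-bis(benzyloxy)-2-[4-(benzyloxy)-3-(4,4,5,5-tetramethyl-1,3,2-dioxaborolan-2-yl)phenyl]-4H-chromen-4-one | CC1(C)OB(c2cc(-c3cc(=O)c4c(OCc5ccccc5)cc(OCc5ccccc5)cc4o3)ccc2OCc2ccccc2)OC1(C)C
F0 | step 1 | none | none
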